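Per mole of starting complex charged, this flask holds 1.50 mol of incoming ligand. Call this n, the turnover allowance: moles of incoming ligand charged per mole of starting complex charged. Each exchange takes one incoming ligand.

| setting | grey | red | green | flask |
|---|---|---|---|---|
| starting complex | 0.15 M | 0.22 M | 0.30 M | 0.30 M |
| incoming ligand | 0.45 M | 0.45 M | 0.90 M | 0.450 M |
| remark | run made earlier | run made earlier | run made earlier |  |
| time |  |  |  | 3.0 h |

- grey (time / min: starting complex / %, complex with one exchanged / %): 20.0: 9, 7; 40.0: 9, 7; 60.0: 10, 9; 80.0: 9, 7; 120: 8, 10
- red (time / min: starting complex / %, complex with one exchanged / %): 8.00: 26, 15; 15.0: 23, 14; 30.0: 26, 15; 60.0: 23, 12; 120: 21, 10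
- green (time / min: starting complex / %, complex with one exchanged / %): 20.0: 13, 6; 40.0: 10, 7; 60.0: 7, 6; 80.0: 11, 7; 120: 11, 6

(scatter of a reading: 1.5 percentage points)

- the reaction counts as stopped when no species that holds the starting complex changes by six tenths of a point or more over the second half of the time

* which holds at 3.0 h: what has brought the reaction to rest, or that it has not come to rest (it is still moving / the incoming ligand has run out first / forward and back rates have come level / all of the starting complex has reacted)
* part of the starting complex gone at 3.0 h
* the complex with one exchanged standing at 3.0 h, as a percentage of the starting complex charged
* the complex with two exchanged standing at 3.0 h, as a percentage of the starting complex charged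

The next run can change the time or change n, and the earlier runs favour n. The grey and green runs share n = 3.00 at different charges, and their mean starting-complex readings, 9.00% and 10.4%, lie close against a scatter of 1.5 percentage points. The red run, at n = 2.05, averages 23.8%. It already reads 26% at 8.00 min, far sooner than this flask's 3.0 h, and 21% at 120 min. So you leave the time and change n. Your reckoning for this flask is rest by 3.0 h, with exchanges per complex charged equal to n = 1.50, and more starting complex standing than the red run reads, since this flask's n is lower than the red run's.

The forecast differs: forward and back rates have come level, with “about 1.14 ligand exchanged per complex”, giving 63.5% gone, 12.5% of the complex with one exchanged and 51% of the complex with two exchanged.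

The flask gives: the incoming ligand has run out first, with 65.9% gone, 13.6% of the complex with one exchanged and 18.2% of the complex with two exchanged.

    starting complex + incoming ligand → leaving ligand + complex with one exchanged (k = 0.0200 L mol⁻¹ s⁻¹)
    complex with one exchanged + incoming ligand → leaving ligand + complex with two exchanged (k = 0.0480 L mol⁻¹ s⁻¹)
    complex with two exchanged + incoming ligand → leaving ligand + complex with three exchanged (k = 0.0410 L mol⁻¹ s⁻¹)
    complex with three exchanged + incoming ligand → leaving ligand + complex with four exchanged (k = 0.0960 L mol⁻¹ s⁻¹)
    crystals ⇌ leaving ligand, rate k5*(cs5 - [leaving ligand]) while solid is left; crystals form when [leaving ligand] > cs5 (solubility = 3.30 mM, k = 0.370 s⁻¹)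
    complex with one exchanged ⇌ isomer of the product (K = 0.710, k = 0.00210 s⁻¹)

The flask has come to rest: incoming ligand, the limiting reagent, stands at 0% of its charge at 3.00 h. At 30.0 h the flask still shows 65.9% gone, 13.6% of the complex with one exchanged and 18.2% of the complex with two exchanged, so ten times the time moves none of these three. Weighting each complex in the flask by its exchanges, with the isomer of the product counted as one exchange, gives 1.50 per complex charged, against n = 1.50.

In the neighbour flask with 0.18 M of incoming ligand, n = 0.600, so at most 60.0% of the starting complex can react. The computed neighbour flask has 38.7% gone, less than that bound, with incoming ligand at 0% of its charge.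

The runs come from a simulation for substances that don't exist, noise included.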